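Readings and results stem from a simulated flask with constants of no real substance, and the scatter is random.

Amounts first: you want the most target, and target is made and lost side by side, so its top lies under a ceiling that you can reckon from the runs.

| flask | starting material | gas | initiator | remark | time |
|---|---|---|---|---|---|
| spring | 0.10 M (fed, over 15 s) | 44 mM (held) | 1.3 mM | run made earlier; the fed solution adds 0.10 times the starting volume |  |
| noon | 0.10 M (fed, over 15 s) | 44 mM (held) | 3 mM | run made earlier; the fed solution adds 0.10 times the starting volume |  |
| flask | 0.10 M (fed, over 15 s) | 44 mM (held) | 2.0 mM | the fed solution adds 0.10 times the starting volume | 50 min |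

| run | time / min | target / % | starting material / % |
|---|---|---|---|
| spring | 2.00 | 8.6 | 87.6 |
| spring | 4.00 | 15.1 | 70.0 |
| spring | 8.00 | 19.0 | 32.0 |
| spring | 15.0 | 4.4 | 0 |
| spring | 25.0 | 0.1 | 0 |
| spring | 50.0 | 0.2 | 0 |
| noon | 2.00 | 10.1 | 84.5 |
| noon | 4.00 | 17.3 | 63.5 |
| noon | 8.00 | 21.3 | 21.0 |
| noon | 15.0 | 2.3 | 0.1 |
| noon | 25.0 | 0.3 | 0 |
| noon | 50.0 | 0.1 | 0 |

(standard deviation of a reading: 0.3 percentage points)

- time, not beyond 50 min, at which the flask holds most target
- the amount of target, in percent of the starting material charged, at that time

- a species is counted by the starting material in it: one ended chains A or self-condensation product counts as two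
- charges are per starting volume, the dose included; the dosed solution carries all of it
- at the start none of reagent is dissolved
- candidate steps: initiator -> 2 initiating radical; starting material + initiating radical -> chain carrier; reagent + chain carrier -> target + initiating radical; 2 chain carrier -> ended chains A; 2 initiating radical -> ended chains B; target -> over-reaction product; gas <-> reagent; 2 starting material -> self-condensation product

Take the numbers in turn. The dose of 15 s ends before the first reading at 2.00 min, so you can treat it as charged at once. The initiator moves the rate weakly in these readings: raising it by a factor of 2.31 from the spring run to the noon run moved the loss of starting material from 0.0927 /min to 0.106 /min of the charge, a factor of 1.14. Read as a first-order loss, the lifetime of target enters the ceiling in full proportion, so that is the number to know well.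

In the noon run, c(starting material) extrapolates to zero near 9.98 min. Taking target there as its 8.00 min reading, the fall to 2.3% at 15.0 min gives a lifetime of 2.25 min. That last reading, good to 0.3 percentage points, is a weak point of this lifetime, which is itself a reading. Between the two runs, this flask's rate comes to 0.0992 /min, so its ceiling, rate times lifetime of target, is 22.4%. At 8.00 min the spring run stood at 0.910 of its ceiling and the noon run at 0.893. I therefore reckon about 20.2% for this flask, near that time.

The forecast gives 20.6% (range 19.8% to 21.5%) at 9 min (range 7.8 min to 10.2 min), a height slightly above my figure, with target “peaking just before starting material is exhausted”.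

The flask gives 20.2% at 8.40 min, inside both ranges.

    initiator → 2 initiating radical (k = 0.00130 /s)
    starting material + initiating radical → chain carrier (k = 1.50 × 10⁵ /M/s)
    reagent + chain carrier → target + initiating radical (k = 13000 /M/s)
    2 chain carrier → ended chains A (k = 1.30 × 10⁶ /M/s)
    2 initiating radical → ended chains B (k = 3.70 × 10⁷ /M/s)
    target → over-reaction product (k = 0.00770 /s)
    gas ⇌ reagent, rate k7*(csat - [reagent]) (kL = 0.00460 /s)
    2 starting material → self-condensation product (k = 1.60 × 10⁻⁵ /M/s)

Taken in proportion to the ceiling, the forecast's height passes the top of its range if a run shows a lifetime of target more than 4.37% above the forecast's own. On the neighbouring flask, with 0.060 M of starting material, taking the same rate in concentration gives a ceiling of 37.3% of its smaller charge, and the same mean share gives 33.6%. That neighbouring flask holds 31.1% at its best.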